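The pyran ring of the isoflavan (O1, C2, C3, C4, C4a, C8a) is traced back to the furan ring of psoralen. An aryl(chloro)carbene that already carries ring B inserts its carbon between furan C2 and C3, so one operation turns the benzofuran into a 3-aryl-2H-chromene. The feature used is that C3, flanked by two CH2 groups, is the only pyran atom bearing ring B. All eleven carbons of psoralen stay in the target: its pyranone afterwards gives the side chain by Rh-catalysed aryl addition (diaryl carbon), enolate hydroxylation (carbinol) and reduction to an epoxide that the aryl Grignard reagent opens. Ir-catalysed hydrogenation sets C3.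

Key step: step 5

Remark: 1, 9, 13 and 23 are taken as catalogue compounds. The sense of induction of (R)-SEGPHOS is assigned by analogy with coumarins; the ThrePHOX antipode is the one that gives 7R. The CIP descriptor of the diaryl carbon changes with the protecting-group pattern (18, 19) without any change in geometry.

Step 1
Reactants: 1 2-hydroxy-3,4-dimethoxybenzaldehyde
Product: 3 2-hydroxy-3,4-dimethoxybenzonitrile, via aldoxime 2 (not isolated)
Conditions: NH2OH·HCl, HCO2Na, HCO2H, reflux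
Reagents that add atoms: hydroxylamine hydrochloride, NO.Cl
Why: One-pot oximation and formic acid dehydration of the aldoxime (aldehyde-to-nitrile conversion) should give the nitrile needed for the amidine, the free ortho phenol being tolerated.

Step 2
Reactants: 3 2-hydroxy-3,4-dimethoxybenzonitrile
Product: 4 3,4-dimethoxy-2-[(triisopropylsilyl)oxy]benzonitrile
Conditions: TIPSCl, imidazole, DMF, 40 °C
Reagents that add atoms: chlorotriisopropylsilane, CC(C)[Si](Cl)(C(C)C)C(C)C
Why: Silyl ether formation masks the phenol that would quench the later carbene, and a silyl group is chosen because, unlike a benzyl or methyl ether, it offers no C–H bond α to oxygen for intramolecular 1,5-insertion of that carbene.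

Step 3
Reactants: 4 3,4-dimethoxy-2-[(triisopropylsilyl)oxy]benzonitrile
Product: 6 3,4-dimethoxy-2-[(triisopropylsilyl)oxy]benzenecarboximidamide hydrochloride, via lithium N,N′-bis(trimethylsilyl)amidinate 5 (not isolated)
Conditions: LiHMDS, THF, 0 °C to rt; then HCl (4 M in dioxane), 0 °C
Reagents that add atoms: lithium bis(trimethylsilyl)amide, [Li]N([Si](C)(C)C)[Si](C)(C)C; hydrogen chloride, Cl
Why: Addition of the silylamide to the nitrile and acid cleavage of the N-silyl groups (silylamide route to amidines) should give the amidinium salt without touching the aryl silyl ether.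

Step 4
Reactants: 6 3,4-dimethoxy-2-[(triisopropylsilyl)oxy]benzenecarboximidamide hydrochloride
Product: 8 3-chloro-3-{3,4-dimethoxy-2-[(triisopropylsilyl)oxy]phenyl}-3H-diazirine, via N,N′-dichloroamidine 7 (not isolated)
Conditions: NaOCl (aq.), LiCl, DMSO/pentane, 0 °C to rt; kept cold and used at once
Reagents that add atoms: sodium hypochlorite, [Na+].[O-]Cl; lithium chloride, [Li+].[Cl-]
Why: Graham oxidation (N-chlorination, base-induced N–N closure and chloride return) converts an amidinium salt into the 3-chloro-3-aryldiazirine, the standard thermal precursor of an aryl(chloro)carbene, and this electron-rich member is labile, so it is carried on as a cold solution.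

Step 5
Reactants: 9 psoralen (7H-furo[3,2-g]chromen-7-one); 8 3-chloro-3-{3,4-dimethoxy-2-[(triisopropylsilyl)oxy]phenyl}-3H-diazirine
Product: 12 7-{3,4-dimethoxy-2-[(triisopropylsilyl)oxy]phenyl}-2H,8H-pyrano[3,2-g]chromen-2-one, via chlorocyclopropane adduct 10 (not isolated), via chromenylium chloride 11 (not isolated)
Conditions: 8 (3 equiv, added cold over 2 h), MeCN, 50 °C, dark; then Bu4NBH4, −40 °C
Reagents that add atoms: none
Why: Thermolysis of 8 releases N2 and the singlet aryl(chloro)carbene, which adds to the enol-ether-like C2=C3 bond of the furan ring of 9 to give cyclopropane 10; disrotatory 2π-electrocyclic opening of 10 with loss of chloride breaks the old furan C2–C3 bond and leaves the carbene carbon, with ring B on it, as C7 of the six-membered chromenylium 11, to which borohydride adds at the oxocarbenium carbon C8. The closest known reaction type is the Ciamician–Dennstedt-type halocarbene ring expansion, known for dihalocarbenes on benzofurans (3-halo-2H-chromenes) and for arylchlorodiazirines on indoles and pyrroles (3-arylquinolines and 3-arylpyridines). The only ring closed is the transient cyclopropane, by concerted [2+1] cheletropic addition; the pyran ring is not closed but arises from the furan ring by one-carbon expansion. No stereocentre survives into 12, so none has to be controlled. The step needs site selectivity for the furan over the pyranone C=C bond, which the electrophilic carbene and the electron-poor coumarin double bond should secure, and a chloride endo to the five-membered ring for the opening, which the exo preference of the bulky aryl group and reversible ionisation of the benzylic C–Cl bond should provide. Hydride attack at C8 rather than C6 is expected for a hard hydride at the position next to oxygen, and the reaction is run in the dark because psoralen is photoactive.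

Step 6
Reactants: 12 7-{3,4-dimethoxy-2-[(triisopropylsilyl)oxy]phenyl}-2H,8H-pyrano[3,2-g]chromen-2-one; 13 2,4-bis(benzyloxy)phenylboronic acid
Product: 14 (4R)-4-[2,4-bis(benzyloxy)phenyl]-7-{3,4-dimethoxy-2-[(triisopropylsilyl)oxy]phenyl}-3,4-dihydro-2H,8H-pyrano[3,2-g]chromen-2-one
Conditions: 13 (2.5 equiv), Rh(acac)(C2H4)2 (3 mol %), (R)-SEGPHOS (3.3 mol %), dioxane/H2O 10:1, 60 °C
Reagents that add atoms: none
Why: Rhodium-catalysed asymmetric 1,4-addition of the arylboronic acid to the coumarin C3=C4 bond (Hayashi–Miyaura reaction) sets C4 by catalyst control, the (R)-SEGPHOS–Rh aryl species adding to the face that gives (R)-4-arylchroman-2-ones from coumarins, while the styrene-type C6=C7 bond is no acceptor.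

Step 7
Reactants: 14 (4R)-4-[2,4-bis(benzyloxy)phenyl]-7-{3,4-dimethoxy-2-[(triisopropylsilyl)oxy]phenyl}-3,4-dihydro-2H,8H-pyrano[3,2-g]chromen-2-one
Product: 15 (4R,7R)-4-[2,4-bis(benzyloxy)phenyl]-7-{3,4-dimethoxy-2-[(triisopropylsilyl)oxy]phenyl}-3,4,7,8-tetrahydro-2H,6H-pyrano[3,2-g]chromen-2-one
Conditions: [Ir(cod)(ThrePHOX)]BArF (2 mol %), H2 (50 bar), CH2Cl2, rt
Reagents that add atoms: none
Why: Iridium N,P-catalysed asymmetric hydrogenation of the trisubstituted, trans-stilbene-like olefin of the 3-aryl-2H-chromene sets C7 (isoflavan C3) by catalyst control, the remote C4 centre having no influence, and leaves benzyl ethers, silyl ether and lactone untouched.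

Step 8
Reactants: 15 (4R,7R)-4-[2,4-bis(benzyloxy)phenyl]-7-{3,4-dimethoxy-2-[(triisopropylsilyl)oxy]phenyl}-3,4,7,8-tetrahydro-2H,6H-pyrano[3,2-g]chromen-2-one
Product: 17 (3S,4R,7R)-4-[2,4-bis(benzyloxy)phenyl]-3-hydroxy-7-{3,4-dimethoxy-2-[(triisopropylsilyl)oxy]phenyl}-3,4,7,8-tetrahydro-2H,6H-pyrano[3,2-g]chromen-2-one, via potassium enolate 16 (not isolated)
Conditions: KHMDS, THF, −78 °C; then 2-(phenylsulfonyl)-3-phenyloxaziridine, −78 °C; NH4Cl (aq.)
Reagents that add atoms: 2-(phenylsulfonyl)-3-phenyloxaziridine, O=S(=O)(c1ccccc1)N1OC1c1ccccc1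
Why: Electrophilic hydroxylation of the lactone enolate with the Davis oxaziridine installs the carbinol oxygen, C3 being set by substrate control because the oxidant approaches anti to the pseudoaxial C4 aryl group (3,4-trans lactone), and the low temperature suppresses ketene formation from the aryl-ester enolate.

Step 9
Reactants: 17 (3S,4R,7R)-4-[2,4-bis(benzyloxy)phenyl]-3-hydroxy-7-{3,4-dimethoxy-2-[(triisopropylsilyl)oxy]phenyl}-3,4,7,8-tetrahydro-2H,6H-pyrano[3,2-g]chromen-2-one
Product: 18 (2S,3S)-3-[2,4-bis(benzyloxy)phenyl]-3-[(3R)-3-{3,4-dimethoxy-2-[(triisopropylsilyl)oxy]phenyl}-7-hydroxychroman-6-yl]propane-1,2-diol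
Conditions: LiAlH4, THF, 0 °C; Rochelle salt work-up
Reagents that add atoms: none
Why: Hydride reduction of the lactone opens it to the primary alcohol and frees the chroman 7-OH without touching either side-chain stereocentre.

Step 10
Reactants: 18 (2S,3S)-3-[2,4-bis(benzyloxy)phenyl]-3-[(3R)-3-{3,4-dimethoxy-2-[(triisopropylsilyl)oxy]phenyl}-7-hydroxychroman-6-yl]propane-1,2-diol
Product: 20 (2S,3R)-3-[2,4-bis(benzyloxy)phenyl]-3-{(3R)-7-(benzyloxy)-3-[2-(benzyloxy)-3,4-dimethoxyphenyl]chroman-6-yl}propane-1,2-diol, via desilylated tetraol 19 (not isolated)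
Conditions: CsF, Cs2CO3, DMF, rt; then BnBr (2.2 equiv), rt
Reagents that add atoms: benzyl bromide, BrCc1ccccc1
Why: Fluoride cleaves the aryl silyl ether and both caesium phenoxides are benzylated (Williamson ether synthesis), the aliphatic diol not being ionised by carbonate, so that every phenol now carries the same protecting group.

Step 11
Reactants: 20 (2S,3R)-3-[2,4-bis(benzyloxy)phenyl]-3-{(3R)-7-(benzyloxy)-3-[2-(benzyloxy)-3,4-dimethoxyphenyl]chroman-6-yl}propane-1,2-diol
Product: 22 (2S)-2-[(R)-[2,4-bis(benzyloxy)phenyl]{(3R)-7-(benzyloxy)-3-[2-(benzyloxy)-3,4-dimethoxyphenyl]chroman-6-yl}methyl]oxirane, via primary tosylate 21 (not isolated)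
Conditions: NaH (2.5 equiv), N-tosylimidazole (1.05 equiv), THF, 0 °C to rt
Reagents that add atoms: none
Why: Selective sulfonylation of the primary alkoxide followed by intramolecular Williamson closure (one-pot diol-to-epoxide conversion) gives the terminal epoxide, and since the secondary C–O bond is not broken the carbinol carbon keeps its configuration.

Step 12
Reactants: 22 (2S)-2-[(R)-[2,4-bis(benzyloxy)phenyl]{(3R)-7-(benzyloxy)-3-[2-(benzyloxy)-3,4-dimethoxyphenyl]chroman-6-yl}methyl]oxirane; 23 4-(benzyloxy)phenylmagnesium bromide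
Product: 24 (1R,2R)-1-[2,4-bis(benzyloxy)phenyl]-1-{(3R)-7-(benzyloxy)-3-[2-(benzyloxy)-3,4-dimethoxyphenyl]chroman-6-yl}-3-[4-(benzyloxy)phenyl]propan-2-ol
Conditions: 23 (2.5 equiv), CuI (10 mol %), THF, −30 to 0 °C; NH4Cl (aq.)
Reagents that add atoms: none
Why: Copper-catalysed SN2 opening of the terminal epoxide by the aryl Grignard reagent at the unhindered CH2 group forms the benzylic C–C bond and releases the secondary alcohol with its configuration intact.

Step 13
Reactants: 24 (1R,2R)-1-[2,4-bis(benzyloxy)phenyl]-1-{(3R)-7-(benzyloxy)-3-[2-(benzyloxy)-3,4-dimethoxyphenyl]chroman-6-yl}-3-[4-(benzyloxy)phenyl]propan-2-ol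
Product: 25 4-[(1R,2R)-2-hydroxy-1-[(3R)-7-hydroxy-3-(2-hydroxy-3,4-dimethoxyphenyl)chroman-6-yl]-3-(4-hydroxyphenyl)propyl]benzene-1,3-diol
Conditions: H2 (1 atm), 10% Pd/C, EtOAc/MeOH, rt
Reagents that add atoms: none
Why: Hydrogenolysis of the five benzyl ethers over palladium frees all phenols under neutral conditions, which the acid-sensitive bis(resorcinyl)methine and the secondary alcohol should tolerate.

Compound list

1 | 2-hydroxy-3,4-dimethoxybenzaldehyde | O=Cc1ccc(OC)c(OC)c1O | starting material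
2 | 2-hydroxy-3,4-dimethoxybenzaldehyde oxime | ON=Cc1ccc(OC)c(OC)c1O | intermediate (not isolated)
3 | 2-hydroxy-3,4-dimethoxybenzonitrile | N#Cc1ccc(OC)c(OC)c1O | intermediate
4 | 3,4-dimethoxy-2-[(triisopropylsilyl)oxy]benzonitrile | N#Cc1ccc(OC)c(OC)c1O[Si](C(C)C)(C(C)C)C(C)C | intermediate
5 | lithium N,N′-bis(trimethylsilyl)-3,4-dimethoxy-2-[(triisopropylsilyl)oxy]benzamidinate | C[Si](C)(C)N=C(N([Li])[Si](C)(C)C)c1ccc(OC)c(OC)c1O[Si](C(C)C)(C(C)C)C(C)C | intermediate (not isolated)
6 | 3,4-dimethoxy-2-[(triisopropylsilyl)oxy]benzenecarboximidamide hydrochloride | Cl.NC(=N)c1ccc(OC)c(OC)c1O[Si](C(C)C)(C(C)C)C(C)C | intermediate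
7 | N,N′-dichloro-3,4-dimethoxy-2-[(triisopropylsilyl)oxy]benzenecarboximidamide | ClN=C(NCl)c1ccc(OC)c(OC)c1O[Si](C(C)C)(C(C)C)C(C)C | intermediate (not isolated)
8 | 3-chloro-3-{3,4-dimethoxy-2-[(triisopropylsilyl)oxy]phenyl}-3H-diazirine | ClC1(N=N1)c1ccc(OC)c(OC)c1O[Si](C(C)C)(C(C)C)C(C)C | intermediate
9 | psoralen (7H-furo[3,2-g]chromen-7-one) | O=C1C=Cc2cc3ccoc3cc2O1 | starting material
10 | chloro(aryl)cyclopropane fused across furan C2–C3 of psoralen (cis-fused, racemic, both chloride epimers) | O=C1C=Cc2cc3c(cc2O1)OC4C3C4(Cl)c5ccc(OC)c(OC)c5O[Si](C(C)C)(C(C)C)C(C)C | intermediate (not isolated)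
11 | 7-{3,4-dimethoxy-2-[(triisopropylsilyl)oxy]phenyl}-2-oxo-2H-pyrano[3,2-g]chromen-9-ium chloride | O=C1C=Cc2cc3cc(-c4ccc(OC)c(OC)c4O[Si](C(C)C)(C(C)C)C(C)C)c[o+]c3cc2O1.[Cl-] | intermediate (not isolated)
12 | 7-{3,4-dimethoxy-2-[(triisopropylsilyl)oxy]phenyl}-2H,8H-pyrano[3,2-g]chromen-2-one | COc1ccc(C2=Cc3cc4C=CC(=O)Oc4cc3OC2)c(O[Si](C(C)C)(C(C)C)C(C)C)c1OC | intermediate
13 | 2,4-bis(benzyloxy)phenylboronic acid | OB(O)c1ccc(OCc2ccccc2)cc1OCc1ccccc1 | starting material
14 | (4R)-4-[2,4-bis(benzyloxy)phenyl]-7-{3,4-dimethoxy-2-[(triisopropylsilyl)oxy]phenyl}-3,4-dihydro-2H,8H-pyrano[3,2-g]chromen-2-one | COc1ccc(C2=Cc3cc4[C@@H](c5ccc(OCc6ccccc6)cc5OCc5ccccc5)CC(=O)Oc4cc3OC2)c(O[Si](C(C)C)(C(C)C)C(C)C)c1OC | intermediate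
15 | (4R,7R)-4-[2,4-bis(benzyloxy)phenyl]-7-{3,4-dimethoxy-2-[(triisopropylsilyl)oxy]phenyl}-3,4,7,8-tetrahydro-2H,6H-pyrano[3,2-g]chromen-2-one | COc1ccc([C@@H]2COc3cc4OC(=O)C[C@H](c5ccc(OCc6ccccc6)cc5OCc5ccccc5)c4cc3C2)c(O[Si](C(C)C)(C(C)C)C(C)C)c1OC | intermediate
16 | potassium enolate of lactone 15 | COc1ccc([C@@H]2COc3cc4OC([O-])=C[C@H](c5ccc(OCc6ccccc6)cc5OCc5ccccc5)c4cc3C2)c(O[Si](C(C)C)(C(C)C)C(C)C)c1OC.[K+] | intermediate (not isolated)
17 | (3S,4R,7R)-4-[2,4-bis(benzyloxy)phenyl]-3-hydroxy-7-{3,4-dimethoxy-2-[(triisopropylsilyl)oxy]phenyl}-3,4,7,8-tetrahydro-2H,6H-pyrano[3,2-g]chromen-2-one | COc1ccc([C@@H]2COc3cc4OC(=O)[C@@H](O)[C@H](c5ccc(OCc6ccccc6)cc5OCc5ccccc5)c4cc3C2)c(O[Si](C(C)C)(C(C)C)C(C)C)c1OC | intermediate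
18 | (2S,3S)-3-[2,4-bis(benzyloxy)phenyl]-3-[(3R)-3-{3,4-dimethoxy-2-[(triisopropylsilyl)oxy]phenyl}-7-hydroxychroman-6-yl]propane-1,2-diol | COc1ccc([C@@H]2COc3cc(O)c([C@@H](c4ccc(OCc5ccccc5)cc4OCc4ccccc4)[C@H](O)CO)cc3C2)c(O[Si](C(C)C)(C(C)C)C(C)C)c1OC | intermediate
19 | (2S,3S)-3-[2,4-bis(benzyloxy)phenyl]-3-[(3R)-7-hydroxy-3-(2-hydroxy-3,4-dimethoxyphenyl)chroman-6-yl]propane-1,2-diol | COc1ccc([C@@H]2COc3cc(O)c([C@@H](c4ccc(OCc5ccccc5)cc4OCc4ccccc4)[C@H](O)CO)cc3C2)c(O)c1OC | intermediate (not isolated)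
20 | (2S,3R)-3-[2,4-bis(benzyloxy)phenyl]-3-{(3R)-7-(benzyloxy)-3-[2-(benzyloxy)-3,4-dimethoxyphenyl]chroman-6-yl}propane-1,2-diol | COc1ccc([C@@H]2COc3cc(OCc4ccccc4)c([C@@H](c4ccc(OCc5ccccc5)cc4OCc4ccccc4)[C@H](O)CO)cc3C2)c(OCc2ccccc2)c1OC | intermediate
21 | (2S,3R)-3-[2,4-bis(benzyloxy)phenyl]-3-{(3R)-7-(benzyloxy)-3-[2-(benzyloxy)-3,4-dimethoxyphenyl]chroman-6-yl}-2-hydroxypropyl 4-methylbenzenesulfonate | COc1ccc([C@@H]2COc3cc(OCc4ccccc4)c([C@@H](c4ccc(OCc5ccccc5)cc4OCc4ccccc4)[C@H](O)COS(=O)(=O)c4ccc(C)cc4)cc3C2)c(OCc2ccccc2)c1OC | intermediate (not isolated)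
22 | (2S)-2-[(R)-[2,4-bis(benzyloxy)phenyl]{(3R)-7-(benzyloxy)-3-[2-(benzyloxy)-3,4-dimethoxyphenyl]chroman-6-yl}methyl]oxirane | COc1ccc([C@@H]2COc3cc(OCc4ccccc4)c([C@@H](c4ccc(OCc5ccccc5)cc4OCc4ccccc4)[C@H]4CO4)cc3C2)c(OCc2ccccc2)c1OC | intermediate
23 | 4-(benzyloxy)phenylmagnesium bromide | Br[Mg]c1ccc(OCc2ccccc2)cc1 | starting material
24 | (1R,2R)-1-[2,4-bis(benzyloxy)phenyl]-1-{(3R)-7-(benzyloxy)-3-[2-(benzyloxy)-3,4-dimethoxyphenyl]chroman-6-yl}-3-[4-(benzyloxy)phenyl]propan-2-ol | COc1ccc([C@@H]2COc3cc(OCc4ccccc4)c([C@@H](c4ccc(OCc5ccccc5)cc4OCc4ccccc4)[C@H](O)Cc4ccc(OCc5ccccc5)cc4)cc3C2)c(OCc2ccccc2)c1OC | intermediate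
25 | 4-[(1R,2R)-2-hydroxy-1-[(3R)-7-hydroxy-3-(2-hydroxy-3,4-dimethoxyphenyl)chroman-6-yl]-3-(4-hydroxyphenyl)propyl]benzene-1,3-diol | COc1ccc([C@@H]2COc3cc(O)c([C@@H](c4ccc(O)cc4O)[C@H](O)Cc4ccc(O)cc4)cc3C2)c(O)c1OC | target

Total step count: 13. Longest linear sequence: 13 steps (1 to 25 through the diazirine branch; 9 steps from psoralen 9).

Steps most likely to fail

Step 5. The carbene may be lost to azine formation with unreacted diazirine, to insertion into its own silyl group or to reaction with the solvent before it meets the only moderately nucleophilic furan double bond. The exo-chloro cyclopropane may fail to ionise, and hydride may be delivered to C6 instead of C8. The fallback keeps the one-carbon ring expansion but uses dichlorocarbene, the halocarbene long known on benzofurans, and attaches ring B afterwards. It sets out from 9: sodium trichloroacetate in DME at 85 °C gives the dichlorocyclopropane adduct F1. Opening with AgBF4 in MeCN and reduction with Bu4NBH4 give the 7-chloro-2H-chromene F2. Purchased 6-bromo-2,3-dimethoxyphenol is silylated (TIPSCl, imidazole) to the aryl bromide F3 and converted by Miyaura borylation (B2pin2, Pd(dppf)Cl2, KOAc) into the pinacol boronate F4. Suzuki–Miyaura coupling of F2 with F4 (Pd(OAc)2, SPhos, K3PO4, toluene/H2O, 80 °C) comes back to the route at 12.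

Step 7. Hydrogenation of the olefin, hindered by the ortho-silyloxy aryl group, may be slow, or the catalyst may discriminate poorly between its faces. The fallback gives up catalyst control. It sets out from 14: hydrogenation with Crabtree's catalyst ([Ir(cod)(PCy3)(py)]PF6, H2, CH2Cl2), which spares benzyl ethers, gives 15 together with its C7 epimer F5. The two are diastereomers because of the C4 centre and are separated by preparative HPLC, which comes back to the route at 15.

Step 8. The aryl-ester enolate may fragment by β-elimination of the phenoxide to a ketene before it is oxidised, or the oxidant may approach the wrong face. The fallback moves the oxidation to a neutral enol derivative. It sets out from 15: LDA in the presence of TMSCl (in situ quench, THF, −78 °C) gives the silyl ketene acetal F6. Rubottom oxidation with dimethyldioxirane at −78 °C, again anti to the C4 aryl group, gives the α-silyloxy lactone F7. Mild desilylation (citric acid, aqueous THF) comes back to the route at 17.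

Further compounds

F1 | step 5 | 1,1-dichlorocyclopropane fused across furan C2–C3 of psoralen | O=C1C=Cc2cc3c(cc2O1)OC4C3C4(Cl)Cl
F2 | step 5 | 7-chloro-2H,8H-pyrano[3,2-g]chromen-2-one | O=C1C=Cc2cc3C=C(Cl)COc3cc2O1
F3 | step 5 | (6-bromo-2,3-dimethoxyphenoxy)triisopropylsilane | COc1ccc(Br)c(O[Si](C(C)C)(C(C)C)C(C)C)c1OC
F4 | step 5 | 2-{3,4-dimethoxy-2-[(triisopropylsilyl)oxy]phenyl}-4,4,5,5-tetramethyl-1,3,2-dioxaborolane | COc1ccc(B2OC(C)(C)C(C)(C)O2)c(O[Si](C(C)C)(C(C)C)C(C)C)c1OC
F5 | step 7 | (4R,7S)-4-[2,4-bis(benzyloxy)phenyl]-7-{3,4-dimethoxy-2-[(triisopropylsilyl)oxy]phenyl}-3,4,7,8-tetrahydro-2H,6H-pyrano[3,2-g]chromen-2-one | COc1ccc([C@H]2COc3cc4OC(=O)C[C@H](c5ccc(OCc6ccccc6)cc5OCc5ccccc5)c4cc3C2)c(O[Si](C(C)C)(C(C)C)C(C)C)c1OC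
F6 | step 8 | trimethylsilyl ketene acetal of lactone 15 | COc1ccc([C@@H]2COc3cc4OC(O[Si](C)(C)C)=C[C@H](c5ccc(OCc6ccccc6)cc5OCc5ccccc5)c4cc3C2)c(O[Si](C(C)C)(C(C)C)C(C)C)c1OC
F7 | step 8 | O-trimethylsilyl ether of hydroxy lactone 17 | COc1ccc([C@@H]2COc3cc4OC(=O)[C@@H](O[Si](C)(C)C)[C@H](c5ccc(OCc6ccccc6)cc5OCc5ccccc5)c4cc3C2)c(O[Si](C(C)C)(C(C)C)C(C)C)c1OC
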